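**Retrosynthetic overview**
1. Target 32 is cut back to the protected trimer 30 (five aryl benzyl ethers, three methyl esters). The enol ether arm is then cut at its C=C bond (olefination with aldehyde 1) and at its aryl O–C bond (carbenoid O–H insertion into phenol 25).
2. The strategy rests on ring B (C1–C2–C3=C4–C4a–C8a): C1 bears the aryl group, C2 an H and a carboxyl, C3 a carboxyl on the C3=C4 bond. This ring is a dearomatized, C2v-symmetric 6,7-dioxygenated naphthalene-2,3-dicarboxylate, so C1 and C4 are equivalent acceptor carbons and C2–H is epimerizable.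
3. The C1–aryl bond is therefore cut back to the C2-symmetric naphthalene bis(oxazoline) 14 and aryllithium 20 (from bromide 19).
4. Ring order: ring A is bought (1); ring B is closed flat as a naphthalene by twofold condensation of phthalaldehyde 6 with succinate 7; the pendant ring C is joined at C1 with dearomatization; the caffeic enol ether arm comes last.

Key step: step 10

Assumption: the sense of induction is taken from the usual model (nitrogen-bound aryllithium delivered to the ring face opposite the oxazoline tert-butyl group), which by geometric analysis requires the (4R)-oxazolines from (R)-tert-leucinol 11 for the (1R) centre; should the sense prove opposite, (S)-tert-leucinol is used with no other change.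

**Route**

Step 1
Reactants: 1 3,4-bis(benzyloxy)benzaldehyde
Product: 2 4,5-bis(benzyloxy)-2-bromobenzaldehyde
Conditions: Br2, NaOAc, AcOH, rt
Reagents that add atoms: bromine, BrBr
Why: electrophilic aromatic bromination should go to C6, para to the 3-benzyloxy group and not flanked by two substituents, while NaOAc buffers the HBr that would otherwise attack the benzyl ethers.

Step 2
Reactants: 2 4,5-bis(benzyloxy)-2-bromobenzaldehyde
Product: 3 2-[4,5-bis(benzyloxy)-2-bromophenyl]-1,3-dioxolane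
Conditions: HOCH2CH2OH, TsOH (cat.), toluene, reflux, Dean–Stark
Reagents that add atoms: ethylene glycol, OCCO
Why: acid-catalysed acetalization with azeotropic removal of water masks the aldehyde against the organolithium of the next step.

Step 3
Reactants: 3 2-[4,5-bis(benzyloxy)-2-bromophenyl]-1,3-dioxolane
Product: 6 4,5-bis(benzyloxy)phthalaldehyde, via aryllithium 4 (not isolated), via acetal aldehyde 5 (not isolated)
Conditions: n-BuLi, THF, −78 °C; DMF, −78 → 0 °C; then 2 M HCl, THF, rt
Reagents that add atoms: N,N-dimethylformamide, CN(C)C=O; water, O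
Why: bromine–lithium exchange outruns benzylic deprotonation at −78 °C, the aryllithium is formylated by DMF (Bouveault formylation), and the acidic work-up collapses the hemiaminal and hydrolyses the dioxolane.

Step 4
Reactants: 6 4,5-bis(benzyloxy)phthalaldehyde; 7 diethyl succinate
Product: 9 6,7-bis(benzyloxy)naphthalene-2,3-dicarboxylic acid, via diethyl diester 8 (not isolated)
Conditions: NaOEt, EtOH, 0 °C → reflux; then aq. NaOH, reflux; HCl to pH 1
Reagents that add atoms: sodium hydroxide, [Na+].[OH-]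
Why: twofold aldol (Stobbe-type) condensation of the two succinate methylene groups with the two aldehydes closes ring B (new bonds C1–C2 and C3–C4) and aromatizes it by loss of two waters, and direct saponification makes any half-ester from the Stobbe pathway irrelevant.

Step 5
Reactants: 9 6,7-bis(benzyloxy)naphthalene-2,3-dicarboxylic acid; 11 (R)-tert-leucinol (two equivalents are built into the product)
Product: 12 6,7-bis(benzyloxy)-N2,N3-bis[(2R)-1-hydroxy-3,3-dimethylbutan-2-yl]naphthalene-2,3-dicarboxamide, via diacid chloride 10 (not isolated)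
Conditions: (COCl)2 (excess), DMF (cat.), CH2Cl2, 0 °C → rt; evaporate; then 11 (2.2 equiv), Et3N, CH2Cl2, −20 °C → rt
Reagents that add atoms: (R)-tert-leucinol (the second equivalent of 11, one per acid chloride group), N[C@@H](CO)C(C)(C)C
Why: Vilsmeier-type activation gives the diacid chloride (excess reagent with DMF catalysis carries any cyclic anhydride on to the dichloride), and each acid chloride group then N-acylates one molecule of the amino alcohol (amine ahead of hydroxyl), low temperature and excess amine favouring the open bis-amide over the cyclic imide.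

Step 6
Reactants: 12 6,7-bis(benzyloxy)-N2,N3-bis[(2R)-1-hydroxy-3,3-dimethylbutan-2-yl]naphthalene-2,3-dicarboxamide
Product: 14 6,7-bis(benzyloxy)-2,3-bis[(4R)-4-tert-butyl-4,5-dihydro-1,3-oxazol-2-yl]naphthalene, via bis-mesylate 13 (not isolated)
Conditions: MsCl, Et3N, CH2Cl2, 0 → 40 °C
Reagents that add atoms: none
Why: O-mesylation and 5-exo-tet displacement by the amide oxygen (cyclodehydration to the 2-oxazoline, as used for tert-butyl oxazoline ligands) leave the stereocentre untouched, so (4R) is retained.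

Step 7
Reactants: 15 5-bromosalicylaldehyde
Product: 16 2-(benzyloxy)-5-bromobenzaldehyde
Conditions: BnBr, K2CO3, DMF, rt
Reagents that add atoms: benzyl bromide, BrCc1ccccc1
Why: Williamson etherification of the phenoxide.

Step 8
Reactants: 16 2-(benzyloxy)-5-bromobenzaldehyde
Product: 18 2-(benzyloxy)-5-bromophenol, via aryl formate 17 (not isolated)
Conditions: mCPBA, CH2Cl2, rt; then K2CO3 (cat.), MeOH, rt
Reagents that add atoms: 3-chloroperbenzoic acid, OOC(=O)c1cccc(Cl)c1
Why: Baeyer–Villiger oxidation with migration of the electron-rich ortho-alkoxyaryl group (Dakin-type) gives the aryl formate, which methanolysis cleaves to the phenol.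

Step 9
Reactants: 18 2-(benzyloxy)-5-bromophenol
Product: 19 [2-(benzyloxy)-5-bromophenoxy](tert-butyl)dimethylsilane
Conditions: TBSCl, imidazole, DMF, rt
Reagents that add atoms: tert-butyldimethylsilyl chloride, CC(C)(C)[Si](C)(C)Cl
Why: silylation of the phenol gives an ether that withstands halogen–lithium exchange at −78 °C and the acid of step 11 yet is removed by methoxide in step 12, so that this one phenol is later freed beside four benzyl ethers.

Step 10
Reactants: 14 6,7-bis(benzyloxy)-2,3-bis[(4R)-4-tert-butyl-4,5-dihydro-1,3-oxazol-2-yl]naphthalene; 19 [2-(benzyloxy)-5-bromophenoxy](tert-butyl)dimethylsilane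
Product: 22 2,2'-[(1R,2S)-6,7-bis(benzyloxy)-1-{4-(benzyloxy)-3-[(tert-butyldimethylsilyl)oxy]phenyl}-1,2-dihydronaphthalene-2,3-diyl]bis[(4R)-4-tert-butyl-4,5-dihydro-1,3-oxazole], via aryllithium 20 (not isolated), via lithium aza-enolate 21 (not isolated)
Conditions: 19, t-BuLi (2 equiv), THF, −78 °C; add 14, −78 → −30 °C; CF3CO2H, −78 °C
Reagents that add atoms: none
Why: Proposed new method: aryllithium 20 binds an oxazoline nitrogen of 14 and is delivered across the N=C–C2=C1 azadiene to C1 (C1–C1' bond), dearomatizing ring B to the lithium aza-enolate 21, which CF3CO2H protonates at C2 (C2–H bond) while C3=C4 stays conjugated to the second oxazoline. The closest known reaction type is the tandem addition of aryllithiums to chiral 2-naphthyloxazolines with trapping at the adjacent carbon, not yet shown on a 2,3-bis(oxazoline). No ring closes in this step. C1 should be set (R) by delivery to the face anti to the tert-butyl group of the (4R)-oxazoline on C2, and C2 is set trans to the aryl group on protonation, any cis epimer being corrected thermodynamically in step 12. The step needs facial selectivity only, because C1 and C4 of the C2-symmetric 14 are homotopic and the anionic 21 resists a second addition. Two equivalents of t-BuLi are used for the exchange so that no alkyl bromide remains to alkylate 21.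

Step 11
Reactants: 22 the (1R,2S)-bis(oxazoline) adduct
Product: 24 bis[(2R)-2-acetamido-3,3-dimethylbutyl] (1R,2S)-6,7-bis(benzyloxy)-1-{4-(benzyloxy)-3-[(tert-butyldimethylsilyl)oxy]phenyl}-1,2-dihydronaphthalene-2,3-dicarboxylate, via ammonium ester salt 23 (not isolated)
Conditions: CF3CO2H, H2O, THF, rt; Na2SO4; then Ac2O, pyridine, CH2Cl2, 0 °C → rt
Reagents that add atoms: water, O; acetic anhydride, CC(=O)OC(C)=O
Why: the protonated oxazolines add water and open to the O-acyl ammonium esters, and immediate N-acetylation blocks O-to-N acyl migration (the mild staged oxazoline cleavage used for dihydronaphthalenes); if some aryl silyl ether is lost here the phenol is acetylated and converges in step 12.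

Step 12
Reactants: 24 the bis(acetamidoalkyl) diester
Product: 25 dimethyl (1R,2S)-6,7-bis(benzyloxy)-1-[4-(benzyloxy)-3-hydroxyphenyl]-1,2-dihydronaphthalene-2,3-dicarboxylate
Conditions: NaOMe, MeOH/THF, 0 → 40 °C, argon; AcOH quench
Reagents that add atoms: methanol (as sodium methoxide), CO
Why: base-catalysed transesterification exchanges both amido-alkyl esters for methyl esters, methoxide removes the aryl TBS group, and reversible deprotonation of the acidic C2–H (ester α-carbon, allylic to C3=C4) should funnel any cis epimer or 1,4-dihydro isomer to the more stable trans 1,2-dihydronaphthalene, fixing C2 as (S).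

Step 13
Reactants: 26 methyl bis(2,2,2-trifluoroethyl)phosphonoacetate
Product: 27 methyl 2-diazo-2-[bis(2,2,2-trifluoroethoxy)phosphoryl]acetate
Conditions: p-ABSA, DBU, MeCN, 0 °C
Reagents that add atoms: 4-acetamidobenzenesulfonyl azide, CC(=O)Nc1ccc(cc1)S(=O)(=O)N=[N+]=[N-]
Why: Regitz diazo transfer to the doubly activated methylene, which the trifluoroethyl phosphonate makes acidic enough for an amidine base.

Step 14
Reactants: 25 the dimethyl ester phenol; 27 methyl 2-diazo-2-[bis(2,2,2-trifluoroethoxy)phosphoryl]acetate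
Product: 28 dimethyl (1R,2S)-6,7-bis(benzyloxy)-1-[4-(benzyloxy)-3-{[bis(2,2,2-trifluoroethoxy)phosphoryl](methoxycarbonyl)methoxy}phenyl]-1,2-dihydronaphthalene-2,3-dicarboxylate (mixture at the phosphonate carbon)
Conditions: Rh2(OAc)4 (2 mol %), toluene, 80 °C
Reagents that add atoms: none
Why: the dirhodium carbenoid from the phosphonodiazoacetate inserts into the phenolic O–H bond (carbenoid O–H insertion) faster than it attacks the electron-poor C3=C4 alkene or benzylic C–H bonds, and the uncontrolled phosphonate carbon is erased in step 15.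

Step 15
Reactants: 28 the α-aryloxy phosphonoacetate; 1 3,4-bis(benzyloxy)benzaldehyde
Product: 30 dimethyl (1R,2S)-6,7-bis(benzyloxy)-1-[4-(benzyloxy)-3-({(1E)-2-[3,4-bis(benzyloxy)phenyl]-1-(methoxycarbonyl)ethenyl}oxy)phenyl]-1,2-dihydronaphthalene-2,3-dicarboxylate, via potassium phosphonate carbanion 29 (not isolated)
Conditions: KN(SiMe3)2 (1.0 equiv), 18-crown-6, THF, −78 °C; then 1, −78 °C
Reagents that add atoms: none
Why: Horner–Wadsworth–Emmons olefination in its Still–Gennari form, where the electron-poor bis(trifluoroethyl) phosphonate and the crown-separated potassium ion make adduct collapse faster than reversion, so the kinetic alkene with the catechol ring cis to the ester (the E enol ether) should result, and one equivalent of base at −78 °C removes the more acidic phosphonate proton in preference to C2–H.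

Step 16
Reactants: 30 the protected trimethyl ester
Product: 31 (1R,2S)-6,7-bis(benzyloxy)-1-[4-(benzyloxy)-3-({(1E)-2-[3,4-bis(benzyloxy)phenyl]-1-carboxyethenyl}oxy)phenyl]-1,2-dihydronaphthalene-2,3-dicarboxylic acid
Conditions: LiOH, THF/MeOH/H2O (degassed), rt → 40 °C, argon; then 1 M HCl
Reagents that add atoms: lithium hydroxide, [Li+].[OH-]
Why: saponification of the three methyl esters while all phenols are still benzylated, with oxygen excluded to prevent base-mediated aromatization of the dihydronaphthalene and with the trans C2 configuration being the thermodynamic one under base.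

Step 17
Reactants: 31 the pentabenzyl triacid
Product: 32 (1R,2S)-1-[3-({(1E)-1-carboxy-2-(3,4-dihydroxyphenyl)ethenyl}oxy)-4-hydroxyphenyl]-6,7-dihydroxy-1,2-dihydronaphthalene-2,3-dicarboxylic acid (CNP0241205.1)
Conditions: BCl3, C6HMe5, CH2Cl2, −78 → −40 °C; H2O quench
Reagents that add atoms: none
Why: Lewis-acid cleavage of the five aryl benzyl ethers with pentamethylbenzene as a non-basic benzyl-cation trap (Friedel–Crafts capture) avoids hydrogenation, which would reduce C3=C4 and the enol ether alkene, and should leave both stereocentres and the E geometry untouched.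

**Compound list**
1 | 3,4-bis(benzyloxy)benzaldehyde | O=Cc1ccc(OCc2ccccc2)c(OCc2ccccc2)c1 | starting material
2 | 4,5-bis(benzyloxy)-2-bromobenzaldehyde | O=Cc1cc(OCc2ccccc2)c(OCc2ccccc2)cc1Br | intermediate
3 | 2-[4,5-bis(benzyloxy)-2-bromophenyl]-1,3-dioxolane | Brc1cc(OCc2ccccc2)c(OCc2ccccc2)cc1C1OCCO1 | intermediate
4 | [4,5-bis(benzyloxy)-2-(1,3-dioxolan-2-yl)phenyl]lithium | [Li]c1cc(OCc2ccccc2)c(OCc2ccccc2)cc1C1OCCO1 | intermediate
5 | 4,5-bis(benzyloxy)-2-(1,3-dioxolan-2-yl)benzaldehyde | O=Cc1cc(OCc2ccccc2)c(OCc2ccccc2)cc1C1OCCO1 | intermediate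
6 | 4,5-bis(benzyloxy)phthalaldehyde | O=Cc1cc(OCc2ccccc2)c(OCc2ccccc2)cc1C=O | intermediate
7 | diethyl succinate | CCOC(=O)CCC(=O)OCC | starting material
8 | diethyl 6,7-bis(benzyloxy)naphthalene-2,3-dicarboxylate | CCOC(=O)c1cc2cc(OCc3ccccc3)c(OCc3ccccc3)cc2cc1C(=O)OCC | intermediate
9 | 6,7-bis(benzyloxy)naphthalene-2,3-dicarboxylic acid | OC(=O)c1cc2cc(OCc3ccccc3)c(OCc3ccccc3)cc2cc1C(=O)O | intermediate
10 | 6,7-bis(benzyloxy)naphthalene-2,3-dicarbonyl dichloride | ClC(=O)c1cc2cc(OCc3ccccc3)c(OCc3ccccc3)cc2cc1C(Cl)=O | intermediate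
11 | (R)-tert-leucinol, (2R)-2-amino-3,3-dimethylbutan-1-ol | N[C@@H](CO)C(C)(C)C | starting material
12 | 6,7-bis(benzyloxy)-N2,N3-bis[(2R)-1-hydroxy-3,3-dimethylbutan-2-yl]naphthalene-2,3-dicarboxamide | O=C(N[C@@H](CO)C(C)(C)C)c1cc2cc(OCc3ccccc3)c(OCc3ccccc3)cc2cc1C(=O)N[C@@H](CO)C(C)(C)C | intermediate
13 | bis(methanesulfonate) of 12 (both primary hydroxyls mesylated, both centres R) | O=C(N[C@@H](COS(C)(=O)=O)C(C)(C)C)c1cc2cc(OCc3ccccc3)c(OCc3ccccc3)cc2cc1C(=O)N[C@@H](COS(C)(=O)=O)C(C)(C)C | intermediate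
14 | 6,7-bis(benzyloxy)-2,3-bis[(4R)-4-tert-butyl-4,5-dihydro-1,3-oxazol-2-yl]naphthalene | CC(C)(C)[C@@H]1COC(=N1)c1cc2cc(OCc3ccccc3)c(OCc3ccccc3)cc2cc1C1=N[C@H](C(C)(C)C)CO1 | intermediate
15 | 5-bromosalicylaldehyde | O=Cc1cc(Br)ccc1O | starting material
16 | 2-(benzyloxy)-5-bromobenzaldehyde | O=Cc1cc(Br)ccc1OCc1ccccc1 | intermediate
17 | 2-(benzyloxy)-5-bromophenyl formate | O=COc1cc(Br)ccc1OCc1ccccc1 | intermediate
18 | 2-(benzyloxy)-5-bromophenol | Oc1cc(Br)ccc1OCc1ccccc1 | intermediate
19 | [2-(benzyloxy)-5-bromophenoxy](tert-butyl)dimethylsilane | CC(C)(C)[Si](C)(C)Oc1cc(Br)ccc1OCc1ccccc1 | intermediate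
20 | {4-(benzyloxy)-3-[(tert-butyldimethylsilyl)oxy]phenyl}lithium | [Li]c1ccc(OCc2ccccc2)c(O[Si](C)(C)C(C)(C)C)c1 | intermediate
21 | lithium aza-enolate of the C1 adduct (C1 as in 22, C2 exocyclic to the N-lithio oxazolidine, C3=C4 retained) | CC(C)(C)[C@@H]1COC(=N1)C2=Cc3cc(OCc4ccccc4)c(OCc4ccccc4)cc3[C@@H](c3ccc(OCc4ccccc4)c(O[Si](C)(C)C(C)(C)C)c3)C2=C2OC[C@@H](C(C)(C)C)N2[Li] | intermediate
22 | 2,2'-[(1R,2S)-6,7-bis(benzyloxy)-1-{4-(benzyloxy)-3-[(tert-butyldimethylsilyl)oxy]phenyl}-1,2-dihydronaphthalene-2,3-diyl]bis[(4R)-4-tert-butyl-4,5-dihydro-1,3-oxazole] | CC(C)(C)[C@@H]1COC(=N1)C1=Cc2cc(OCc3ccccc3)c(OCc3ccccc3)cc2[C@@H](c2ccc(OCc3ccccc3)c(O[Si](C)(C)C(C)(C)C)c2)[C@@H]1C1=N[C@H](C(C)(C)C)CO1 | intermediate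
23 | bis[(2R)-2-ammonio-3,3-dimethylbutyl] (1R,2S)-6,7-bis(benzyloxy)-1-{4-(benzyloxy)-3-[(tert-butyldimethylsilyl)oxy]phenyl}-1,2-dihydronaphthalene-2,3-dicarboxylate bis(trifluoroacetate) | CC(C)(C)[C@@H]([NH3+])COC(=O)C1=Cc2cc(OCc3ccccc3)c(OCc3ccccc3)cc2[C@@H](c2ccc(OCc3ccccc3)c(O[Si](C)(C)C(C)(C)C)c2)[C@@H]1C(=O)OC[C@H]([NH3+])C(C)(C)C.[O-]C(=O)C(F)(F)F.[O-]C(=O)C(F)(F)F | intermediate
24 | bis[(2R)-2-acetamido-3,3-dimethylbutyl] (1R,2S)-6,7-bis(benzyloxy)-1-{4-(benzyloxy)-3-[(tert-butyldimethylsilyl)oxy]phenyl}-1,2-dihydronaphthalene-2,3-dicarboxylate | CC(C)(C)[C@@H](NC(C)=O)COC(=O)C1=Cc2cc(OCc3ccccc3)c(OCc3ccccc3)cc2[C@@H](c2ccc(OCc3ccccc3)c(O[Si](C)(C)C(C)(C)C)c2)[C@@H]1C(=O)OC[C@H](NC(C)=O)C(C)(C)C | intermediate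
25 | dimethyl (1R,2S)-6,7-bis(benzyloxy)-1-[4-(benzyloxy)-3-hydroxyphenyl]-1,2-dihydronaphthalene-2,3-dicarboxylate | COC(=O)C1=Cc2cc(OCc3ccccc3)c(OCc3ccccc3)cc2[C@@H](c2ccc(OCc3ccccc3)c(O)c2)[C@@H]1C(=O)OC | intermediate
26 | methyl bis(2,2,2-trifluoroethyl)phosphonoacetate | COC(=O)CP(=O)(OCC(F)(F)F)OCC(F)(F)F | starting material
27 | methyl 2-diazo-2-[bis(2,2,2-trifluoroethoxy)phosphoryl]acetate | COC(=O)C(=[N+]=[N-])P(=O)(OCC(F)(F)F)OCC(F)(F)F | intermediate
28 | dimethyl (1R,2S)-6,7-bis(benzyloxy)-1-[4-(benzyloxy)-3-{[bis(2,2,2-trifluoroethoxy)phosphoryl](methoxycarbonyl)methoxy}phenyl]-1,2-dihydronaphthalene-2,3-dicarboxylate (mixture at the phosphonate carbon) | COC(=O)C1=Cc2cc(OCc3ccccc3)c(OCc3ccccc3)cc2[C@@H](c2ccc(OCc3ccccc3)c(OC(C(=O)OC)P(=O)(OCC(F)(F)F)OCC(F)(F)F)c2)[C@@H]1C(=O)OC | intermediate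
29 | potassium salt of 28 deprotonated at the phosphonate carbon (ester enolate form) | COC(=O)C1=Cc2cc(OCc3ccccc3)c(OCc3ccccc3)cc2[C@@H](c2ccc(OCc3ccccc3)c(OC(=C([O-])OC)P(=O)(OCC(F)(F)F)OCC(F)(F)F)c2)[C@@H]1C(=O)OC.[K+] | intermediate
30 | dimethyl (1R,2S)-6,7-bis(benzyloxy)-1-[4-(benzyloxy)-3-({(1E)-2-[3,4-bis(benzyloxy)phenyl]-1-(methoxycarbonyl)ethenyl}oxy)phenyl]-1,2-dihydronaphthalene-2,3-dicarboxylate | COC(=O)C1=Cc2cc(OCc3ccccc3)c(OCc3ccccc3)cc2[C@@H](c2ccc(OCc3ccccc3)c(O/C(=C/c3ccc(OCc4ccccc4)c(OCc4ccccc4)c3)C(=O)OC)c2)[C@@H]1C(=O)OC | intermediate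
31 | (1R,2S)-6,7-bis(benzyloxy)-1-[4-(benzyloxy)-3-({(1E)-2-[3,4-bis(benzyloxy)phenyl]-1-carboxyethenyl}oxy)phenyl]-1,2-dihydronaphthalene-2,3-dicarboxylic acid | OC(=O)C1=Cc2cc(OCc3ccccc3)c(OCc3ccccc3)cc2[C@@H](c2ccc(OCc3ccccc3)c(O/C(=C/c3ccc(OCc4ccccc4)c(OCc4ccccc4)c3)C(=O)O)c2)[C@@H]1C(=O)O | intermediate
32 | (1R,2S)-1-[3-({(1E)-1-carboxy-2-(3,4-dihydroxyphenyl)ethenyl}oxy)-4-hydroxyphenyl]-6,7-dihydroxy-1,2-dihydronaphthalene-2,3-dicarboxylic acid (CNP0241205.1) | O=C(O)C1=Cc2cc(O)c(O)cc2[C@@H](c2ccc(O)c(O/C(=C/c3ccc(O)c(O)c3)C(=O)O)c2)[C@@H]1C(=O)O | target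

**Totals**
Total step count: 17. Longest linear sequence: 13 steps (steps 1–6, 10–12, 14–17, from aldehyde 1).

**Steps most likely to fail**

Step 10 (the one step beyond established precedent). The two neighbouring oxazolines may twist out of the naphthalene plane, so that conjugate delivery of the aryllithium becomes slow or poorly face-selective, and the electron-rich ring lowers acceptor strength; the outcome would be low conversion or erosion of the C1 configuration. The fallback uses known reactions only, sets out from bromo acetal 3 and aryl bromide 19, and returns at 25. Heck coupling of 3 with methyl acrylate (Pd(OAc)2, P(o-tol)3, Et3N, DMF, 100 °C) should give methyl (E)-3-[4,5-bis(benzyloxy)-2-(1,3-dioxolan-2-yl)phenyl]acrylate F1. Aryllithium 20, made from 19 as in step 10, is borylated (B(OiPr)3, then dilute acid) to {4-(benzyloxy)-3-[(tert-butyldimethylsilyl)oxy]phenyl}boronic acid F2. Hayashi–Miyaura 1,4-addition of F2 to F1 (monovalent rhodium, [Rh(OH)(cod)]2 with BINAP or a chiral diene, dioxane/H2O, 50 °C, ligand enantiomer chosen by the established face model for E-enoates) should give methyl (3R)-3-{4-(benzyloxy)-3-[(tert-butyldimethylsilyl)oxy]phenyl}-3-[4,5-bis(benzyloxy)-2-(1,3-dioxolan-2-yl)phenyl]propanoate F3, which carries the C1 centre. Enolate alkylation (LiN(iPr)2, THF, −78 °C; BrCH2CO2Me) gives the dimethyl 2-[(R)-diarylmethyl]succinate F4 as an epimer mixture at the new carbon. Mild acetal hydrolysis (dilute HCl, THF, rt) frees the aldehyde in dimethyl 2-[(R)-{4-(benzyloxy)-3-[(tert-butyldimethylsilyl)oxy]phenyl}(4,5-bis(benzyloxy)-2-formylphenyl)methyl]succinate F5. NaOMe in MeOH then effects intramolecular aldol condensation of the succinate methylene onto the aldehyde (C3–C4 bond, dehydration to C3=C4), desilylation and C2 equilibration, returning to 25.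

Step 15. The alkene with the aryl group cis to the ester is the kinetic, less stable isomer, so geometric control may erode through reversible adduct formation, and the amide base may also deprotonate C2–H and lead to aldol by-products or kinetic reprotonation. The fallback fixes the geometry on a small fragment, avoids strong base on the advanced intermediate, sets out from 26, 1 and 25, and returns at 30. Phosphonate 26 is deprotonated (NaH, THF, 0 °C) and brominated with N-bromosuccinimide to methyl bromo[bis(2,2,2-trifluoroethoxy)phosphoryl]acetate F6. Olefination of 1 with F6 (KN(SiMe3)2, 18-crown-6, THF, −78 °C) should give, after separation of any isomer, methyl (E)-2-bromo-3-[3,4-bis(benzyloxy)phenyl]prop-2-enoate F7 with the aryl group cis to the ester. Ullmann-type vinylation of phenol 25 with F7 (CuI, copper monoiodide, N,N-dimethylglycine, Cs2CO3, dioxane, 60 °C), a C–O coupling that proceeds with retention at the vinyl carbon, returns to 30.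

Step 11. Opening of the two hindered tert-butyl oxazolines may stall, or acyl migration from O to N may outrun N-acetylation and leave hydroxy amides that resist methanolysis. The fallback activates by N-alkylation instead of protonation, sets out from 22 and returns at 25. Methylation (MeOTf, CH2Cl2, 0 °C → rt) gives the bis(3-methyloxazolinium) bis(triflate) F8. Alkaline hydrolysis (2 M NaOH, THF/MeOH, rt → 50 °C, argon; then HCl), which also removes the silyl ether, gives (1R,2S)-6,7-bis(benzyloxy)-1-[4-(benzyloxy)-3-hydroxyphenyl]-1,2-dihydronaphthalene-2,3-dicarboxylic acid F9. Chemoselective esterification of the two carboxylic acids (Me3SiCHN2, MeOH/toluene, 0 °C) and a brief NaOMe equilibration of C2 return to 25.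

**Further compounds**
F1 | step 10 | methyl (E)-3-[4,5-bis(benzyloxy)-2-(1,3-dioxolan-2-yl)phenyl]acrylate | COC(=O)/C=C/c1cc(OCc2ccccc2)c(OCc2ccccc2)cc1C1OCCO1
F2 | step 10 | {4-(benzyloxy)-3-[(tert-butyldimethylsilyl)oxy]phenyl}boronic acid | OB(O)c1ccc(OCc2ccccc2)c(O[Si](C)(C)C(C)(C)C)c1
F3 | step 10 | methyl (3R)-3-{4-(benzyloxy)-3-[(tert-butyldimethylsilyl)oxy]phenyl}-3-[4,5-bis(benzyloxy)-2-(1,3-dioxolan-2-yl)phenyl]propanoate | COC(=O)C[C@H](c1ccc(OCc2ccccc2)c(O[Si](C)(C)C(C)(C)C)c1)c1cc(OCc2ccccc2)c(OCc2ccccc2)cc1C1OCCO1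
F4 | step 10 | dimethyl 2-[(R)-{4-(benzyloxy)-3-[(tert-butyldimethylsilyl)oxy]phenyl}[4,5-bis(benzyloxy)-2-(1,3-dioxolan-2-yl)phenyl]methyl]succinate (mixture at C2) | COC(=O)CC(C(=O)OC)[C@H](c1ccc(OCc2ccccc2)c(O[Si](C)(C)C(C)(C)C)c1)c1cc(OCc2ccccc2)c(OCc2ccccc2)cc1C1OCCO1
F5 | step 10 | dimethyl 2-[(R)-{4-(benzyloxy)-3-[(tert-butyldimethylsilyl)oxy]phenyl}(4,5-bis(benzyloxy)-2-formylphenyl)methyl]succinate (mixture at C2) | COC(=O)CC(C(=O)OC)[C@H](c1ccc(OCc2ccccc2)c(O[Si](C)(C)C(C)(C)C)c1)c1cc(OCc2ccccc2)c(OCc2ccccc2)cc1C=O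
F6 | step 15 | methyl bromo[bis(2,2,2-trifluoroethoxy)phosphoryl]acetate | COC(=O)C(Br)P(=O)(OCC(F)(F)F)OCC(F)(F)F
F7 | step 15 | methyl (E)-2-bromo-3-[3,4-bis(benzyloxy)phenyl]prop-2-enoate | Br/C(=C/c1ccc(OCc2ccccc2)c(OCc2ccccc2)c1)C(=O)OC
F8 | step 11 | 2,2'-[(1R,2S)-6,7-bis(benzyloxy)-1-{4-(benzyloxy)-3-[(tert-butyldimethylsilyl)oxy]phenyl}-1,2-dihydronaphthalene-2,3-diyl]bis[(4R)-4-tert-butyl-3-methyl-4,5-dihydro-1,3-oxazol-3-ium] bis(trifluoromethanesulfonate) | CC(C)(C)[C@@H]1COC(=[N+]1C)C1=Cc2cc(OCc3ccccc3)c(OCc3ccccc3)cc2[C@@H](c2ccc(OCc3ccccc3)c(O[Si](C)(C)C(C)(C)C)c2)[C@@H]1C1=[N+](C)[C@H](C(C)(C)C)CO1.[O-]S(=O)(=O)C(F)(F)F.[O-]S(=O)(=O)C(F)(F)F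
F9 | step 11 | (1R,2S)-6,7-bis(benzyloxy)-1-[4-(benzyloxy)-3-hydroxyphenyl]-1,2-dihydronaphthalene-2,3-dicarboxylic acid | OC(=O)C1=Cc2cc(OCc3ccccc3)c(OCc3ccccc3)cc2[C@@H](c2ccc(OCc3ccccc3)c(O)c2)[C@@H]1C(=O)O
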